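Measure time not in hours but in turns of the first step, the hours multiplied by its rate constant and by the charge.

the same everywhere: time 8.0 h

| run | substrate | partner | remark |
|---|---|---|---|
| cedar | 0.010 M | 10.0 mM | everything together at the start |
| ash | 0.010 M | 10.0 mM (fed, over 3.0 h) | all else is in the flask from the start; the feed brings no volume worth counting |
| oak | 0.010 M (fed, over 3.0 h) | 10.0 mM | all else is in the flask from the start; the feed brings no volume worth counting |
| alder | 0.010 M (in portions, 4, over 3.0 h) | 10.0 mM | first portion at the start, last at 3.0 h |

    substrate + partner → intermediate + released group (k1 = 18 L mol⁻¹ h⁻¹)
    intermediate → product (k2 = 0.44 h⁻¹)

* the best flask by amount of product, in percent of the substrate charged; "all alike" if 1.5 percentage points covers them all (cedar / ash / oak / alder / all alike)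
* amount of product at the end, in percent of the substrate charged, cedar
* amount of product at the end, in percent of the substrate charged, ash
* amount of product at the end, in percent of the substrate charged, oak
* amount of product at the end, in percent of the substrate charged, alder

Begin with cedar. Substrate and partner are charged equally and fall together, so the fraction of substrate left at clock reading θ is one over one plus θ, and the end of cedar reads 1.44.

Now divide the rate of the first step at the full charges by the rate of the feed: hours drop out of the ratio and leave 0.540, the dosing number. It stands below one, so even at the full charges, which a fed flask does not have while its feed runs, the first step would run at about half of the feed rate, and the fed charge accumulates. Treat each fed flask, then, as a batch started late by the mean arrival of its charge, 1.50 h in ash, oak and alder alike, which takes half of the dosing number off the clock. For intermediate, take the rate of the first step one intermediate lifetime earlier, 2.27 h before the end, and divide it by the rate constant of the second step.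

In fractions of the charge, my reckoning gives:

| Flask | Clock at end | Substrate left | Intermediate | Product |
|---|---|---|---|---|
| cedar | 1.44 | 0.410 | 0.0992 | 0.491 |
| ash, oak, alder | 1.17 | 0.461 | 0.132 | 0.407 |

Read the clock column first: the fed row runs behind cedar by 0.270. Read across: that lag leaves more substrate and more intermediate, and both come out of product, so the fed flasks trail cedar by 8.4 percentage points, more than the margin of 1.5 points.

The forecast names cedar, with 48.8 %, 41 %, 41 % and 41.3 % in the order asked, on the ground that “any delay in bringing the reactants together costs product”. My reckoning gives one value for the three fed flasks, where the forecast sets alder slightly apart.

The flasks give 48.8 %, 41.1 %, 41.1 % and 41.0 % in that order, which puts cedar first. At the end of alder, the half-life of substrate by the first step is 8.3 h, longer than the 1.6 h of intermediate by the second, which makes the first the rate-limiting step there, with substrate at 46.5 % of the charge against 12.5 % as intermediate. Shorten the feed of oak to 0.900 h, and the dosing number becomes 0.162, from which the same reckoning gives 46.8 %; that oak run ends at 46.7 %.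

The constants are assumed, and the outcome is calculated.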